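The constants split into fast exchanges and slow exits, so I turn them into times at the charged amounts.

in all of them: time 3.0 min
- violet: substrate 0.083 M; partner 0.0913 M (fed, over 2.5 min); all else is in the flask from the start; the feed brings no volume worth counting
- grey: substrate 0.083 M (fed, over 2.5 min); partner 0.0913 M; all else is in the flask from the start; the feed brings no volume worth counting
- red: substrate 0.083 M; partner 0.0913 M (in portions, 2, over 2.5 min); first portion at the start, last at 2.5 min
- green: substrate 0.083 M; partner 0.0913 M; everything together at the start

    substrate ⇌ intermediate A (K1 = 12, k1 = 1.40 s⁻¹)
    substrate ⇌ dormant form (K2 = 9.17, k2 = 0.677 s⁻¹)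
    intermediate C ⇌ intermediate E (K3 = 3.10, k3 = 0.171 s⁻¹)
    intermediate B → intermediate C (k4 = 0.00359 s⁻¹)
    target ⇌ isomer of the product (K5 = 1.34, k5 = 0.0458 s⁻¹)
    intermediate A ⇌ intermediate B (K6 = 1.44, k6 = 0.118 s⁻¹)
    partner + intermediate D → target (k7 = 1.02 L mol⁻¹ s⁻¹)
    partner + intermediate A → intermediate D (k8 = 0.133 L mol⁻¹ s⁻¹)

* which flask leads in amount of isomer of the product, in percent of the substrate charged ("all alike" within 1.5 percentage points) (violet / grey / red / green / all alike)
* how much isomer of the product is there at the end, in percent of the substrate charged: violet
* how much isomer of the product is there at the end, in percent of the substrate charged: grey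
* how much isomer of the product is there at the end, in percent of the substrate charged: red
* how much isomer of the product is there at the end, in percent of the substrate charged: green

The exchange of intermediate A with intermediate B has a relaxation half-life of 3.47 s, longer than those of substrate with intermediate A and with the dormant form but far shorter than 3.0 min. So I treat these four species as one pool, in which intermediate A holds a fraction 0.304 and intermediate B holds 1.44 times that.

The pool leaks to intermediate C at 0.0944 min⁻¹. At charged partner it is captured by partner at 0.222 min⁻¹, which is faster. Intermediate D then lasts 10.7 s, less than the pool's capture time.

What I carry is the capture ratio ρ, capture by partner over leak to intermediate C at the charged partner, a selectivity factor in which the fraction of intermediate A cancels while the split 1.44 between intermediate B and intermediate A stays: 2.35. With x the mean partner as a fraction of its charge, and y the fraction of the substrate charge that has become target or isomer of the product: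

y = [xρ / (1 + xρ)] · [1 − exp(−kl·(1 + xρ)·t)]

First way, green with x held at 1: y = 43.0 %.

Second way, the partner's ledger. Each target costs two partners, which makes partner the limiting reagent, with a ceiling of y = 55.0 %. The first y would spend 78.1 % of the partner, so holding x at 1 is what cheats. Taking half of that spending as the mean loss gives:

green: x = 0.609, y = 29.3 %

Target and isomer of the product relax with a half-life of 0.144 min, short against 3.0 min, so the isomer takes a share 0.573 of y. Violet and red offer the same mean partner, and in grey the pool arrives on average 1.25 min late, so I run the same two passes on them:

violet, red: x = 0.583, y = 28.3 %; then x = 0.326, y = 17.1 %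

grey, contact 1.75 min: x = 1, y = 29.8 %; then x = 0.729, y = 22.8 %

So I commit to isomer of the product at 9.78 % in violet, 13.1 % in grey, 9.78 % in red and 16.8 % in green, with green leading.

The forecast says green, with 10.3 % for violet, 11.6 % for grey, 9.8 % for red and 16.3 % for green, on the ground “Having partner present early beats the slow leak”. Its grey lies below mine.

The simulation gives green, with 9.91 % for violet, 10.9 % for grey, 9.51 % for red and 16.6 % for green.

Green leads red by 7 percentage points. With the falling back of intermediate B to intermediate A taken away, that lead is 2.4 points, and with the falling back of the dormant form to substrate taken away instead, it is 3.3 points, so these two returns act together in it. In the flask with 0.23 M of partner, the capture ratio becomes 5.92. Two passes give y = 73.5 %, then x = 1.85 and y = 63.4 %, so isomer of the product 36.3 %. The computed result is 34.2 %.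

(The rate constants come from no measurement; no experiment stands behind them.)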